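**Retrosynthetic overview**
1. Target 27 ⇐ acetylation and fluoride desilylation of diene ester 24; the (E)-diene ⇐ hydrozirconation–vinylation of a C9 but-2-ynyl group; C3 methylene ⇐ deoxygenation of a 3-ketone.
2. Rings A and B together ⇐ Mn(OAc)3/Cu(OAc)2 oxidative radical bicyclization of the acyclic 2-methyl-3-oxo ester 17. Ring A closes first (C4–C5), ring B second (C10–C9), and oxidative termination gives the exocyclic alkene. The C7 silyl ether is the only stereocentre carried in.
3. 17 ⇐ γ-alkylation of the dianion of keto ester 15 with allylic bromide 12.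
4. 12 ⇐ enantioselective vinylogous Mukaiyama aldol of enynal 5 with tiglate dienolate 7; 5 ⇐ prenyl chloride + propynylmagnesium bromide, then SeO2.

Position numbers C1–C20 in the text are labdane numbers. The target is 7α-acetoxylabda-8(17),12E,14-trien-19-oic acid (4β-CO2H, 5α-H, 9α-H, 10β-CH3).
Assumption: the (R,R)-bisphosphoramide/SiCl4 catalyst delivers the dienolate to the Re face of enal 5, as it does with cinnamaldehyde-type enals, giving (5R)-9; if the sense is opposite, the (S,S)-catalyst is used and nothing else changes.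

**Route**

Step 1
Reactants: 1 1-chloro-3-methylbut-2-ene (prenyl chloride); 2 prop-1-yn-1-ylmagnesium bromide
Product: 3 6-methylhept-5-en-2-yne
Conditions: CuI (5 mol%), THF, 0 °C → 50 °C
Reagents that add atoms: none
Why: Copper-catalysed SN2 allyl–alkynyl coupling at the unhindered primary carbon (SN2′ attack would have to build a quaternary carbon); no stereocentre is formed.

Step 2
Reactants: 3 6-methylhept-5-en-2-yne
Product: 5 (2E)-2-methylhept-2-en-5-ynal, via allylic alcohol 4 (not isolated)
Conditions: SeO2 (1.2 equiv), 1,4-dioxane, H2O (2 equiv), 90 °C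
Reagents that add atoms: selenium dioxide, O=[Se]=O
Why: Riley allylic oxidation (ene reaction then [2,3]-sigmatropic shift) oxidises the (E)-methyl of the trisubstituted alkene selectively and carries alcohol 4 on to the conjugated (E)-enal, the propargylic positions reacting more slowly.

Step 3
Reactants: 6 ethyl (2E)-2-methylbut-2-enoate (ethyl tiglate)
Product: 7 tert-butyl[(1-ethoxy-2-methylbuta-1,3-dien-1-yl)oxy]dimethylsilane (ketene-acetal E/Z mixture, used as such)
Conditions: LiN(iPr)2 (1.1 equiv), DMPU, THF, −78 °C; TBSCl, −78 °C → rt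
Reagents that add atoms: tert-butyldimethylsilyl chloride, CC(C)(C)[Si](C)(C)Cl
Why: Kinetic γ-deprotonation of the enoate and O-silylation of the extended enolate give the silyl dienolate needed for a vinylogous Mukaiyama aldol.

Step 4
Reactants: 5 (2E)-2-methylhept-2-en-5-ynal; 7 silyl dienolate
Product: 9 ethyl (2E,5R,6E)-5-hydroxy-2,6-dimethylundeca-2,6-dien-9-ynoate, via trichlorosilyl ether 8 (not isolated)
Conditions: SiCl4 (1.1 equiv), (R,R)-binaphthyl-2,2′-diamine-derived bisphosphoramide (2 mol%), i-Pr2NEt (10 mol%), CH2Cl2, −72 °C; aq. NaHCO3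
Reagents that add atoms: none
Why: Lewis-base-activated SiCl4 vinylogous Mukaiyama aldol (Denmark type) in which the chiral trichlorosilyl cation binds the enal and the dienolate attacks through its γ-carbon on the Re face, setting the future C7 as R and the (E)-trisubstituted enoate in one step.

Step 5
Reactants: 9 hydroxy ester
Product: 10 ethyl (2E,5R,6E)-5-[(tert-butyldimethylsilyl)oxy]-2,6-dimethylundeca-2,6-dien-9-ynoate
Conditions: TBSCl (1.3 equiv), imidazole (2.5 equiv), DMF, rt
Reagents that add atoms: tert-butyldimethylsilyl chloride, CC(C)(C)[Si](C)(C)Cl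
Why: Imidazole-promoted O-silylation protects the secondary allylic alcohol for the hydride and dianion steps without touching the stereocentre.

Step 6
Reactants: 10 silyl ether ester
Product: 11 (2E,5R,6E)-5-[(tert-butyldimethylsilyl)oxy]-2,6-dimethylundeca-2,6-dien-9-yn-1-ol
Conditions: i-Bu2AlH (2.3 equiv), CH2Cl2, −78 °C; aq. Rochelle salt
Reagents that add atoms: none
Why: 1,2-Reduction of the enoate by i-Bu2AlH gives the (E)-allylic alcohol with alkene geometry, alkyne and silyl ether untouched.

Step 7
Reactants: 11 allylic alcohol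
Product: 12 {[(2E,5R,6E)-1-bromo-2,6-dimethylundeca-2,6-dien-9-yn-5-yl]oxy}(tert-butyl)dimethylsilane
Conditions: CBr4 (1.2 equiv), PPh3 (1.25 equiv), CH2Cl2, 0 °C
Reagents that add atoms: carbon tetrabromide, BrC(Br)(Br)Br
Why: Appel bromination proceeds by SN2 displacement at the primary allylic carbon under neutral conditions, so there is no allylic transposition and no loss of the silyl ether.

Step 8
Reactants: 13 ethyl 2-methyl-3-oxobutanoate; 14 2-(trimethylsilyl)ethanol
Product: 15 2-(trimethylsilyl)ethyl 2-methyl-3-oxobutanoate (racemic)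
Conditions: DMAP (10 mol%), toluene, reflux, 4 Å molecular sieves (removal of EtOH)
Reagents that add atoms: none
Why: DMAP-catalysed transesterification of a β-keto ester, driven by removal of ethanol, installs an ester that fluoride can later cleave by alkyl–oxygen fragmentation even at the hindered axial C19 position.

Step 9
Reactants: 15 2-(trimethylsilyl)ethyl 2-methyl-3-oxobutanoate; 12 allylic bromide
Product: 17 2-(trimethylsilyl)ethyl (6E,9R,10E)-9-[(tert-butyldimethylsilyl)oxy]-2,6,10-trimethyl-3-oxopentadeca-6,10-dien-13-ynoate (C2 epimers), via dilithium dianion 16 (not isolated)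
Conditions: 15 (1.3 equiv), LiN(iPr)2 (2.6 equiv), THF, 0 °C; 12, −78 → 0 °C; aq. NH4Cl
Reagents that add atoms: none
Why: Huckin–Weiler dianion alkylation, in which the more basic terminal (γ) carbanion displaces the primary allylic bromide by SN2 with retention of the (E)-geometry; the C2 epimer mixture is irrelevant because C2 becomes the radical centre (C4) in the next step.

Step 10
Reactants: 17 acyclic keto ester
Product: 18 2-(trimethylsilyl)ethyl (1R,4aR,5R,7R,8aR)-5-(but-2-yn-1-yl)-7-[(tert-butyldimethylsilyl)oxy]-1,4a-dimethyl-6-methylidene-2-oxodecahydronaphthalene-1-carboxylate (3-oxo, 7α-OTBS, 8(17)-ene, 19-ester)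
Conditions: Mn(OAc)3·2H2O (2.2 equiv), Cu(OAc)2·H2O (1.0 equiv), degassed AcOH, 0.03 M, 25 °C, 16 h; chromatography
Reagents that add atoms: none
Why: Proposed new method: the ring construction itself is the known Mn(OAc)3/Cu(OAc)2 oxidative radical polyene cyclization of a 2-methyl-3-oxo ester (the tertiary C4 radical closes ring A 6-endo through a chair with the ester axial and cis to the C10 methyl, the C10 radical closes ring B 6-endo on the (E)-alkene to put H5 and H9 trans to that methyl, and divalent copper turns the C8 radical into the exocyclic alkene), and what is new is the use of the C7 silyloxy stereocentre as the only source of absolute configuration: in the ring-B chair the OTBS group goes axial (7α) to avoid A(1,2) strain with the C8 methyl and to align σ*(C–O) with the reacting π bond, so (7R)-17 channels the natural ring-A antipode into 18, while the other ring-A antipode, expected in similar amount because ring A closes remote from C7, ends as a separable 7-equatorial diastereomer; the closest known reaction types are auxiliary-controlled trivalent-manganese radical cyclizations and allylic-substituent-controlled cation–olefin cyclizations.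

Step 11
Reactants: 18 bicyclic keto ester
Product: 20 2-(trimethylsilyl)ethyl (1S,4aR,5R,7R,8aR)-5-(but-2-yn-1-yl)-7-[(tert-butyldimethylsilyl)oxy]-1,4a-dimethyl-6-methylidenedecahydronaphthalene-1-carboxylate, via tosylhydrazone 19 (not isolated)
Conditions: TsNHNH2 (1.5 equiv), AcOH (cat.), EtOH, 70 °C; evaporate; catecholborane (3 equiv), CHCl3, 0 °C → rt; NaOAc·3H2O, 60 °C
Reagents that add atoms: none
Why: Tosylhydrazone reduction (Caglioti/Kabalka type), in which hydroboration of the C=N bond, loss of sulfinate and extrusion of N2 from the diazene replace the C3 carbonyl by CH2 under conditions that spare the ester, silyl ether, alkyne and exocyclic alkene; no stereocentre is touched.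

Step 12
Reactants: 20 deoxygenated bicyclic ester; 21 vinyl bromide
Product: 24 2-(trimethylsilyl)ethyl (1S,4aR,5R,7R,8aR)-7-[(tert-butyldimethylsilyl)oxy]-1,4a-dimethyl-6-methylidene-5-[(2E)-3-methylpenta-2,4-dien-1-yl]decahydronaphthalene-1-carboxylate, via alkenylzirconocene 22 (not isolated), via alkenylzinc chloride 23 (not isolated)
Conditions: Cp2Zr(H)Cl (1.6 equiv), THF, 40 °C; ZnCl2 (1.6 equiv), 0 °C; 21 (3 equiv), Pd(PPh3)4 (5 mol%), rt
Reagents that add atoms: none
Why: Hydrozirconation–Negishi coupling, in which syn addition of Zr–H puts zirconium on the less hindered, methyl-bearing alkyne carbon after equilibration and transmetalation to zinc and palladium-catalysed vinylation proceed with retention, fixing the 12E geometry.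

Step 13
Reactants: 24 diene silyl ether ester
Product: 25 (1S,4aR,5R,7R,8aR)-7-hydroxy-1,4a-dimethyl-6-methylidene-5-[(2E)-3-methylpenta-2,4-dien-1-yl]decahydronaphthalene-1-carboxylic acid
Conditions: Bu4NF (4 equiv), THF, 40 °C; aq. NH4Cl
Reagents that add atoms: none
Why: Fluoride cleaves the silyl ether and fragments the 2-(trimethylsilyl)ethyl ester (β-silyl elimination to ethylene and fluorotrimethylsilane), which frees the hindered axial acid without attack at its carbonyl and without acid that would harm the diene.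

Step 14
Reactants: 25 hydroxy acid
Product: 27 (1S,4aR,5R,7R,8aR)-7-acetoxy-1,4a-dimethyl-6-methylidene-5-[(2E)-3-methylpenta-2,4-dien-1-yl]decahydronaphthalene-1-carboxylic acid (target), via mixed anhydride 26 (not isolated)
Conditions: Ac2O (5 equiv), pyridine, DMAP (10 mol%), CH2Cl2, rt; then THF/aq. NaHCO3, rt; acidify to pH 4 (citric acid)
Reagents that add atoms: acetic anhydride, CC(=O)OC(C)=O
Why: DMAP-catalysed O-acetylation of the axial 7α-alcohol with retention, any mixed anhydride at C19 being hydrolysed back to the acid during the bicarbonate work-up.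

**Compound list**
1 | 1-chloro-3-methylbut-2-ene (prenyl chloride) | CC(C)=CCCl | starting material
2 | prop-1-yn-1-ylmagnesium bromide | CC#C[Mg]Br | starting material
3 | 6-methylhept-5-en-2-yne | CC#CCC=C(C)C | intermediate
4 | (2E)-2-methylhept-2-en-5-yn-1-ol (formed in the flask) | CC#CC/C=C(\C)CO | intermediate
5 | (2E)-2-methylhept-2-en-5-ynal | CC#CC/C=C(\C)C=O | intermediate
6 | ethyl (2E)-2-methylbut-2-enoate (ethyl tiglate) | C/C=C(\C)C(=O)OCC | starting material
7 | tert-butyl[(1-ethoxy-2-methylbuta-1,3-dien-1-yl)oxy]dimethylsilane (E/Z mixture) | C=CC(C)=C(OCC)O[Si](C)(C)C(C)(C)C | intermediate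
8 | ethyl (2E,5R,6E)-2,6-dimethyl-5-[(trichlorosilyl)oxy]undeca-2,6-dien-9-ynoate (formed in the flask) | CC#CC/C=C(\C)[C@H](O[Si](Cl)(Cl)Cl)C/C=C(\C)C(=O)OCC | intermediate
9 | ethyl (2E,5R,6E)-5-hydroxy-2,6-dimethylundeca-2,6-dien-9-ynoate | CC#CC/C=C(\C)[C@H](O)C/C=C(\C)C(=O)OCC | intermediate
10 | ethyl (2E,5R,6E)-5-[(tert-butyldimethylsilyl)oxy]-2,6-dimethylundeca-2,6-dien-9-ynoate | CC#CC/C=C(\C)[C@H](O[Si](C)(C)C(C)(C)C)C/C=C(\C)C(=O)OCC | intermediate
11 | (2E,5R,6E)-5-[(tert-butyldimethylsilyl)oxy]-2,6-dimethylundeca-2,6-dien-9-yn-1-ol | CC#CC/C=C(\C)[C@H](O[Si](C)(C)C(C)(C)C)C/C=C(\C)CO | intermediate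
12 | {[(2E,5R,6E)-1-bromo-2,6-dimethylundeca-2,6-dien-9-yn-5-yl]oxy}(tert-butyl)dimethylsilane | CC#CC/C=C(\C)[C@H](O[Si](C)(C)C(C)(C)C)C/C=C(\C)CBr | intermediate
13 | ethyl 2-methyl-3-oxobutanoate | CCOC(=O)C(C)C(C)=O | starting material
14 | 2-(trimethylsilyl)ethanol | C[Si](C)(C)CCO | starting material
15 | 2-(trimethylsilyl)ethyl 2-methyl-3-oxobutanoate (racemic) | CC(=O)C(C)C(=O)OCC[Si](C)(C)C | intermediate
16 | dilithium dianion of 15 (formed in the flask) | [Li+].[Li+].C=C([O-])C(C)=C([O-])OCC[Si](C)(C)C | intermediate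
17 | 2-(trimethylsilyl)ethyl (6E,9R,10E)-9-[(tert-butyldimethylsilyl)oxy]-2,6,10-trimethyl-3-oxopentadeca-6,10-dien-13-ynoate (C2 epimers) | CC#CC/C=C(\C)[C@H](O[Si](C)(C)C(C)(C)C)C/C=C(\C)CCC(=O)C(C)C(=O)OCC[Si](C)(C)C | intermediate
18 | 2-(trimethylsilyl)ethyl (1R,4aR,5R,7R,8aR)-5-(but-2-yn-1-yl)-7-[(tert-butyldimethylsilyl)oxy]-1,4a-dimethyl-6-methylidene-2-oxodecahydronaphthalene-1-carboxylate | CC#CC[C@H]1C(=C)[C@H](O[Si](C)(C)C(C)(C)C)C[C@@H]2[C@]1(C)CCC(=O)[C@]2(C)C(=O)OCC[Si](C)(C)C | intermediate
19 | p-toluenesulfonylhydrazone of 18 at the ring ketone (C=N geometry open; formed in the flask) | CC#CC[C@H]1C(=C)[C@H](O[Si](C)(C)C(C)(C)C)C[C@@H]2[C@]1(C)CCC(=NNS(=O)(=O)c1ccc(C)cc1)[C@]2(C)C(=O)OCC[Si](C)(C)C | intermediate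
20 | 2-(trimethylsilyl)ethyl (1S,4aR,5R,7R,8aR)-5-(but-2-yn-1-yl)-7-[(tert-butyldimethylsilyl)oxy]-1,4a-dimethyl-6-methylidenedecahydronaphthalene-1-carboxylate | CC#CC[C@H]1C(=C)[C@H](O[Si](C)(C)C(C)(C)C)C[C@@H]2[C@]1(C)CCC[C@]2(C)C(=O)OCC[Si](C)(C)C | intermediate
21 | vinyl bromide | C=CBr | starting material
22 | (E)-alkenylzirconocene chloride from 20, Cp2ZrCl on C13 (formed in the flask; Cp drawn σ-bonded) | C/C(=C\C[C@H]1C(=C)[C@H](O[Si](C)(C)C(C)(C)C)C[C@@H]2[C@]1(C)CCC[C@]2(C)C(=O)OCC[Si](C)(C)C)[Zr](Cl)(C1C=CC=C1)C1C=CC=C1 | intermediate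
23 | (E)-alkenylzinc chloride from 22 (formed in the flask) | C/C(=C\C[C@H]1C(=C)[C@H](O[Si](C)(C)C(C)(C)C)C[C@@H]2[C@]1(C)CCC[C@]2(C)C(=O)OCC[Si](C)(C)C)[Zn]Cl | intermediate
24 | 2-(trimethylsilyl)ethyl (1S,4aR,5R,7R,8aR)-7-[(tert-butyldimethylsilyl)oxy]-1,4a-dimethyl-6-methylidene-5-[(2E)-3-methylpenta-2,4-dien-1-yl]decahydronaphthalene-1-carboxylate | C=C/C(C)=C/C[C@H]1C(=C)[C@H](O[Si](C)(C)C(C)(C)C)C[C@@H]2[C@]1(C)CCC[C@]2(C)C(=O)OCC[Si](C)(C)C | intermediate
25 | (1S,4aR,5R,7R,8aR)-7-hydroxy-1,4a-dimethyl-6-methylidene-5-[(2E)-3-methylpenta-2,4-dien-1-yl]decahydronaphthalene-1-carboxylic acid | C=C/C(C)=C/C[C@H]1C(=C)[C@H](O)C[C@@H]2[C@]1(C)CCC[C@]2(C)C(=O)O | intermediate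
26 | acetic mixed anhydride of the target at C19 (formed in the flask) | C=C/C(C)=C/C[C@H]1C(=C)[C@H](OC(C)=O)C[C@@H]2[C@]1(C)CCC[C@]2(C)C(=O)OC(C)=O | intermediate
27 | (1S,4aR,5R,7R,8aR)-7-acetoxy-1,4a-dimethyl-6-methylidene-5-[(2E)-3-methylpenta-2,4-dien-1-yl]decahydronaphthalene-1-carboxylic acid | C=C/C(C)=C/C[C@H]1C(=C)[C@H](OC(C)=O)C[C@@H]2[C@]1(C)CCC[C@]2(C)C(=O)O | target

**Step count and risks**
Total steps: 14. Longest linear sequence: 12 (steps 1, 2, 4, 5, 6, 7, 9, 10, 11, 12, 13, 14). The enantiomeric purity of 27 equals that of 9, because the step-10 diastereomers are separated.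

Most likely to fail:

Step 10. The radical cascade itself has close precedent, but C7 can only sort the two ring-A antipodes, not bias their formation. At best about half of the bicyclic material is 18 (realistically 20–25% isolated), with olefin isomers from the termination as further by-products.

Step 11. The C3 ketone sits next to the quaternary C4 bearing an axial ester, so hydrazone formation may be sluggish or incomplete. Fallback, setting out from 18 and coming back at 20: NaBH4 in MeOH reduces the ketone to the 3-hydroxy ester F1 (either C3 epimer serves). 1,1′-Thiocarbonyldiimidazole with DMAP in 1,2-dichloroethane at 70 °C converts it to the imidazolyl thiocarbonate F2 under non-basic conditions that avoid retro-aldol cleavage. Barton–McCombie reduction (Bu3SnH, AIBN, toluene, 100 °C) then gives 20.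

Step 12. The risks are incomplete regiocontrol in the hydrozirconation of the hindered 2-alkyne and a slow zirconium-to-zinc-to-palladium relay at a trisubstituted alkenyl centre. Fallback, setting out from 20 and coming back at 24: the one-pot relay is given up. Hydrozirconation (Cp2Zr(H)Cl, THF) is quenched with I2 to give the discrete (E)-vinyl iodide F3, which is freed from its regioisomer by chromatography. The C13–C14 bond is then made by Stille coupling with tributyl(vinyl)stannane (Pd2(dba)3, AsPh3, NMP, rt) to give 24.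

**Further compounds**
F1 | step 11 | 3-hydroxy analogue of 18 (C3 epimers) | CC#CC[C@H]1C(=C)[C@H](O[Si](C)(C)C(C)(C)C)C[C@@H]2[C@]1(C)CCC(O)[C@]2(C)C(=O)OCC[Si](C)(C)C
F2 | step 11 | O-(1H-imidazol-1-ylcarbonothioyl) derivative of F1 | CC#CC[C@H]1C(=C)[C@H](O[Si](C)(C)C(C)(C)C)C[C@@H]2[C@]1(C)CCC(OC(=S)n1ccnc1)[C@]2(C)C(=O)OCC[Si](C)(C)C
F3 | step 12 | (E)-C13 vinyl iodide from 20, side chain CH2–CH=C(CH3)I | C/C(I)=C\C[C@H]1C(=C)[C@H](O[Si](C)(C)C(C)(C)C)C[C@@H]2[C@]1(C)CCC[C@]2(C)C(=O)OCC[Si](C)(C)C
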